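**Strategy.** The furan-3(2H)-one ring (ring O, C10, C1, C2, C3; germacranolide numbering) is read as a cyclised 4-hydroxy-2-yn-1-one, so its O–C3 bond is the last ring bond made. The precursor is a strained ten-membered carbocyclic ynediol carrying C10–OH, C1–OH and C2≡C3, with the trans α-methylene lactone, the 8-methacrylate and the cis C4=C5 bond already in place; it comes from Nozaki–Hiyama–Kishi closure of C1–C2. In one operation, oxidation at C1 and gold-catalysed transannular 5-endo-dig addition of the tertiary C10 hydroxyl to C3 create the bridging enol ether, the C2=C3 bond and the complete oxa-bridged skeleton, driven by release of cycloalkyne strain.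

Key step: step 18

Remark on numbering: C1 ketone, C2=C3 enol ether, C4(=C5) bearing C15 (CH2OH), C6 lactone oxygen, C7, C8 ester, C9, C10 (methyl C14), C11(=C13)–C12 lactone carbonyl. By CIP analysis of the given structure the target is 6R,7R,8R,10R.

Assumption: the (S,S)-ProPhenol/Me2Zn catalyst is taken to transfer the alkynyl group to the Si face of enal 7; if the sense is the opposite, the (R,R)-ligand is used in step 5.

Step 1
Reactants: 1 but-2-yne-1,4-diol
Product: 2 4-[(tert-butyldiphenylsilyl)oxy]but-2-yn-1-ol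
Conditions: NaH (1.0 equiv), THF, 0 °C; then TBDPSCl (1.0 equiv), rt
Reagents that add atoms: tert-butyl(chloro)diphenylsilane (TBDPSCl), CC(C)(C)[Si](Cl)(c1ccccc1)c1ccccc1
Why: Silylation of the sparingly soluble monosodium alkoxide of a symmetric diol should favour the mono-ether, and the TBDPS group is chosen to survive every step up to the last.

Step 2
Reactants: 2 4-[(tert-butyldiphenylsilyl)oxy]but-2-yn-1-ol
Product: 4 (Z)-4-[(tert-butyldiphenylsilyl)oxy]-3-iodobut-2-en-1-ol, via cyclic alkenylalanate 3 (not isolated)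
Conditions: NaAlH2(OCH2CH2OCH3)2 (Red-Al), THF, 0 °C; then I2, THF, −78 °C to 0 °C
Reagents that add atoms: iodine, II
Why: Hydroxyl-directed trans-hydroalumination puts hydride on the alkyne carbon next to the CH2O–Al group and aluminium on the distal carbon inside a five-membered oxaluminole, and iodinolysis of the C–Al bond with retention should give the iodoalkene with iodine on C4 cis to the free hydroxymethyl group (C6).

Step 3
Reactants: 4 (Z)-4-[(tert-butyldiphenylsilyl)oxy]-3-iodobut-2-en-1-ol; 5 ethynyltrimethylsilane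
Product: 6 (E)-3-{[(tert-butyldiphenylsilyl)oxy]methyl}-5-(trimethylsilyl)pent-2-en-4-yn-1-ol (alkynyl group cis to CH2OH)
Conditions: Pd(PPh3)2Cl2 (2 mol %), CuI (4 mol %), Et3N, THF, rt
Reagents that add atoms: none
Why: Sonogashira coupling proceeds with retention of alkene geometry, so C3 ends up cis to C6 as the cis C4=C5 ring bond requires.

Step 4
Reactants: 6 (E)-3-{[(tert-butyldiphenylsilyl)oxy]methyl}-5-(trimethylsilyl)pent-2-en-4-yn-1-ol
Product: 7 (E)-3-{[(tert-butyldiphenylsilyl)oxy]methyl}-5-(trimethylsilyl)pent-2-en-4-ynal (alkynyl group cis to CHO)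
Conditions: MnO2 (excess), CH2Cl2, rt
Reagents that add atoms: none
Why: Neutral heterogeneous oxidation of the allylic alcohol with MnO2 should give the enal without isomerising the trisubstituted double bond.

Step 5
Reactants: 7 (E)-3-{[(tert-butyldiphenylsilyl)oxy]methyl}-5-(trimethylsilyl)pent-2-en-4-ynal; 8 tert-butyldimethyl(prop-2-yn-1-yloxy)silane
Product: 10 (4R,5E)-1-[(tert-butyldimethylsilyl)oxy]-6-{[(tert-butyldiphenylsilyl)oxy]methyl}-8-(trimethylsilyl)oct-5-ene-2,7-diyn-4-ol, via alkynylzinc 9 (not isolated)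
Conditions: (S,S)-ProPhenol (10 mol %), Me2Zn (3 equiv), Ph3PO (20 mol %), 8 (3 equiv), toluene, 0 °C
Reagents that add atoms: none
Why: In the zinc–ProPhenol-catalysed asymmetric alkynylation the dinuclear zinc complex binds the enal and delivers the zinc acetylide to the Si face of the carbonyl, which should set C6 as R under catalyst control.

Step 6
Reactants: 10 (4R,5E)-1-[(tert-butyldimethylsilyl)oxy]-6-{[(tert-butyldiphenylsilyl)oxy]methyl}-8-(trimethylsilyl)oct-5-ene-2,7-diyn-4-ol
Product: 12 (2Z,4R,5E)-1-[(tert-butyldimethylsilyl)oxy]-6-{[(tert-butyldiphenylsilyl)oxy]methyl}-2-iodo-8-(trimethylsilyl)octa-2,5-dien-7-yn-4-ol, via cyclic alkenylalanate 11 (not isolated)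
Conditions: NaAlH2(OCH2CH2OCH3)2, THF, −20 °C to 0 °C; then I2, THF, −78 °C
Reagents that add atoms: iodine, II
Why: The free C6 hydroxyl directs trans-hydroalumination of the propargylic alkyne (hydride to C7, aluminium to C11 in a five-membered chelate), which should be faster at low temperature than vinylogous delivery to the silyl-capped enyne, and iodinolysis with retention places iodine on C11 cis to C6.

Step 7
Reactants: 12 (2Z,4R,5E)-1-[(tert-butyldimethylsilyl)oxy]-6-{[(tert-butyldiphenylsilyl)oxy]methyl}-2-iodo-8-(trimethylsilyl)octa-2,5-dien-7-yn-4-ol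
Product: 13 (5R)-3-{[(tert-butyldimethylsilyl)oxy]methyl}-5-[(E)-2-{[(tert-butyldiphenylsilyl)oxy]methyl}-4-(trimethylsilyl)but-1-en-3-yn-1-yl]furan-2(5H)-one
Conditions: Pd(PPh3)2Cl2 (5 mol %), CO (1 atm), iPr2NEt, THF, 45 °C
Reagents that add atoms: carbon monoxide, [C-]#[O+]
Why: In this carbonylative lactonisation, oxidative addition of zerovalent palladium into the C–I bond and CO insertion give an acylpalladium that the cis-disposed C6 hydroxyl traps, forming the butenolide (C12 from CO) without touching the C6 stereocentre.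

Step 8
Reactants: 13 (5R)-3-{[(tert-butyldimethylsilyl)oxy]methyl}-5-[(E)-2-{[(tert-butyldiphenylsilyl)oxy]methyl}-4-(trimethylsilyl)but-1-en-3-yn-1-yl]furan-2(5H)-one
Product: 14 (5R)-3-(bromomethyl)-5-[(E)-2-{[(tert-butyldiphenylsilyl)oxy]methyl}-4-(trimethylsilyl)but-1-en-3-yn-1-yl]furan-2(5H)-one
Conditions: Ph3PBr2 (1.3 equiv), CH2Cl2, 0 °C to rt
Reagents that add atoms: dibromotriphenylphosphorane, BrP(Br)(c1ccccc1)(c1ccccc1)c1ccccc1
Why: Direct conversion of a primary allylic TBS ether into the bromide (bromide-induced Si–O cleavage, then SN2 collapse of the oxyphosphonium) should leave the bulkier TBDPS ether and the C–SiMe3 bond intact.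

Step 9
Reactants: 15 (R)-citramalic acid
Product: 16 (R)-2-methylbutane-1,2,4-triol
Conditions: BH3·SMe2, B(OMe)3, THF, 0 °C to rt; MeOH quench
Reagents that add atoms: none
Why: Borane reduces both carboxylic acids to primary alcohols while the tertiary carbinol centre, which becomes C10, is untouched.

Step 10
Reactants: 16 (R)-2-methylbutane-1,2,4-triol
Product: 17 (R)-2-(2,2,4-trimethyl-1,3-dioxolan-4-yl)ethan-1-ol
Conditions: 2,2-dimethoxypropane, acetone, TsOH (cat.), rt
Reagents that add atoms: 2,2-dimethoxypropane, COC(C)(C)OC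
Why: Under thermodynamic acetalisation the five-membered dioxolane on the primary/tertiary 1,2-diol should be favoured over the six-membered 1,3-dioxane, which would suffer 1,3-diaxial methyl contacts, leaving the C8 hydroxyl free.

Step 11
Reactants: 17 (R)-2-(2,2,4-trimethyl-1,3-dioxolan-4-yl)ethan-1-ol
Product: 18 (R)-2-(2,2,4-trimethyl-1,3-dioxolan-4-yl)acetaldehyde
Conditions: IBX (2-iodoxybenzoic acid), EtOAc, 75 °C
Reagents that add atoms: none
Why: IBX oxidation of the primary alcohol is neutral, so the acetonide survives and the aldehyde has no α-stereocentre to lose.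

Step 12
Reactants: 14 (5R)-3-(bromomethyl)-5-[(E)-2-{[(tert-butyldiphenylsilyl)oxy]methyl}-4-(trimethylsilyl)but-1-en-3-yn-1-yl]furan-2(5H)-one; 18 (R)-2-(2,2,4-trimethyl-1,3-dioxolan-4-yl)acetaldehyde
Product: 20 (4R,5R)-4-{(1S)-1-hydroxy-2-[(4R)-2,2,4-trimethyl-1,3-dioxolan-4-yl]ethyl}-3-methylidene-5-[(E)-2-{[(tert-butyldiphenylsilyl)oxy]methyl}-4-(trimethylsilyl)but-1-en-3-yn-1-yl]oxolan-2-one (6R,7R,8S,10R), via allylchromium dichloride 19 (not isolated)
Conditions: CrCl2 (3 equiv), THF, 0 °C to rt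
Reagents that add atoms: none
Why: In this Nozaki–Hiyama allylation the allylchromium attacks the aldehyde through its γ-carbon C7 on the lactone face anti to the C6 substituent (6,7-trans), and the closed chair transition state with the ring-locked E-type allyl unit and an equatorial aldehyde substituent should give the anti carbinol (8S), which is the C8 epimer on purpose and is corrected in step 13.

Step 13
Reactants: 20 Barbier adduct (6R,7R,8S,10R); 21 methacrylic acid
Product: 22 (1R)-1-{(2R,3R)-4-methylidene-5-oxo-2-[(E)-2-{[(tert-butyldiphenylsilyl)oxy]methyl}-4-(trimethylsilyl)but-1-en-3-yn-1-yl]oxolan-3-yl}-2-[(4R)-2,2,4-trimethyl-1,3-dioxolan-4-yl]ethyl 2-methylprop-2-enoate (6R,7R,8R,10R)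
Conditions: PPh3, DIAD, toluene, 0 °C to rt (betaine pre-formed, then 20 and 21)
Reagents that add atoms: none
Why: Mitsunobu esterification displaces the alkoxyphosphonium at C8 by methacrylate in an SN2 step with inversion, so one operation installs the ester and converts 8S into the required 8R.

Step 14
Reactants: 22 methacrylate (6R,7R,8R,10R)
Product: 23 the corresponding 1-iodoalkyne (C2–I in place of C2–SiMe3)
Conditions: NIS, AgNO3 (10 mol %), acetone, rt, dark
Reagents that add atoms: N-iodosuccinimide, O=C1CCC(=O)N1I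
Why: Silver-catalysed iododesilylation of an alkynylsilane is selective for the C(sp)–Si bond and leaves the silyl ether, acetonide and acrylate-type alkenes alone.

Step 15
Reactants: 23 iodoalkyne acetonide
Product: 24 iodoalkyne 1,10-diol (C1 primary OH, C10 tertiary OH)
Conditions: AcOH/H2O/THF (3:1:1), 45 °C
Reagents that add atoms: none
Why: Mild acid hydrolysis of the terminal acetonide should spare the TBDPS ether, lactone, methacrylate and iodoalkyne.

Step 16
Reactants: 24 iodoalkyne 1,10-diol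
Product: 25 iodoalkyne α-hydroxy aldehyde (C1 aldehyde, free C10–OH)
Conditions: IBX, DMSO, rt; used crude
Reagents that add atoms: none
Why: IBX oxidises the primary hydroxyl of a 1,2-diol to the α-hydroxy aldehyde without glycol cleavage and cannot oxidise the tertiary hydroxyl.

Step 17
Reactants: 25 iodoalkyne α-hydroxy aldehyde
Product: 27 ten-membered cyclic ynediol (C1 carbinol as a mixture of epimers; 6R,7R,8R,10R; C3 cis to C6 across C4=C5), via alkynylchromium dichloride 26 (not isolated)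
Conditions: CrCl2 (8 equiv), NiCl2 (2 mol %), THF, 2 mM, slow addition, rt
Reagents that add atoms: none
Why: In this Nozaki–Hiyama–Kishi macrocyclisation the nickel-catalysed alkynylchromium adds only to the aldehyde, the cis C4=C5 bond and the trans lactone hold the two termini on the same side, and the C1 configuration does not matter because C1 is oxidised next.

Step 18
Reactants: 27 ten-membered cyclic ynediol
Product: 29 15-O-TBDPS furanone (complete skeleton), via macrocyclic hydroxy ynone 28 (not isolated)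
Conditions: IBX, EtOAc, 60 °C; filtration, solvent switch; then Ph3PAuNTf2 (5 mol %), CH2Cl2, rt
Reagents that add atoms: none
Why: IBX oxidises the secondary propargylic carbinol of the 1,2-diol to the ketone without glycol cleavage, giving the strained cyclodecenynone 28, a 4-hydroxy-2-yn-1-one with the C10 hydroxyl held across the ring from C3; the cationic monovalent gold complex then π-activates C2≡C3, the hydroxyl oxygen adds to C3 anti to gold, and protodeauration at C2 gives the enol ether. The closest known reaction type is the gold-catalysed (or base-mediated) cycloisomerisation of 4-hydroxyalk-2-yn-1-ones to furan-3(2H)-ones, an intramolecular oxa-Michael addition. The furanone ring (O, C10, C1, C2, C3) closes in the 5-endo-dig mode through the new O–C3 bond, which also bridges the ten-membered carbocycle. No stereocentre is created: C10 comes unchanged from (R)-citramalic acid, and the new C2=C3 bond can only be cis inside the five-membered ring. The step needs oxygen attack at C3 and not C2, and reaction of the alkyne and not of the methylene lactone, the methacrylate or C4=C5; C3 is the β-carbon of the ynone and attack at C2 would be a 4-exo closure, the carbophilic gold selects the alkyne, and the tertiary hydroxyl is the only nucleophile within reach. Relief of bent-alkyne strain on going to the sp2 enol ether should make the closure fast and irreversible.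

Step 19
Reactants: 29 15-O-TBDPS furanone
Product: 30 target compound (goyazensolide-type furanoheliangolide, 6R,7R,8R,10R)
Conditions: HF·pyridine, pyridine, THF, 0 °C to rt
Reagents that add atoms: none
Why: Buffered fluoride desilylation of the primary TBDPS ether is mildly acidic and should not add to the α-methylene lactone, the methacrylate or the vinylogous ester.

**Compound list**

1 | but-2-yne-1,4-diol | OCC#CCO | starting material
2 | 4-[(tert-butyldiphenylsilyl)oxy]but-2-yn-1-ol | OCC#CCO[Si](c1ccccc1)(c1ccccc1)C(C)(C)C | intermediate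
3 | sodium cyclic alkenylalanate from 2 (2,2-bis(2-methoxyethoxy)-2,5-dihydro-1,2-oxaluminol-2-uide with the silyloxymethyl group on C3) | [Na+].COCCO[Al-]1(OCCOC)OCC=C1CO[Si](c1ccccc1)(c1ccccc1)C(C)(C)C | intermediate (not isolated)
4 | (Z)-4-[(tert-butyldiphenylsilyl)oxy]-3-iodobut-2-en-1-ol | OC/C=C(I)/CO[Si](c1ccccc1)(c1ccccc1)C(C)(C)C | intermediate
5 | ethynyltrimethylsilane | C#C[Si](C)(C)C | starting material
6 | (E)-3-{[(tert-butyldiphenylsilyl)oxy]methyl}-5-(trimethylsilyl)pent-2-en-4-yn-1-ol | OC/C=C(C#C[Si](C)(C)C)/CO[Si](c1ccccc1)(c1ccccc1)C(C)(C)C | intermediate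
7 | (E)-3-{[(tert-butyldiphenylsilyl)oxy]methyl}-5-(trimethylsilyl)pent-2-en-4-ynal | O=C/C=C(C#C[Si](C)(C)C)/CO[Si](c1ccccc1)(c1ccccc1)C(C)(C)C | intermediate
8 | tert-butyldimethyl(prop-2-yn-1-yloxy)silane | C#CCO[Si](C)(C)C(C)(C)C | starting material
9 | methyl{3-[(tert-butyldimethylsilyl)oxy]prop-1-yn-1-yl}zinc | C[Zn]C#CCO[Si](C)(C)C(C)(C)C | intermediate (not isolated)
10 | (4R,5E)-1-[(tert-butyldimethylsilyl)oxy]-6-{[(tert-butyldiphenylsilyl)oxy]methyl}-8-(trimethylsilyl)oct-5-ene-2,7-diyn-4-ol | C[Si](C)(C)C#C/C(CO[Si](c1ccccc1)(c1ccccc1)C(C)(C)C)=C\[C@H](C#CCO[Si](C)(C)C(C)(C)C)O | intermediate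
11 | sodium cyclic alkenylalanate from 10 (aluminium bound to O6 and C11) | [Na+].C[Si](C)(C)C#C/C(CO[Si](c1ccccc1)(c1ccccc1)C(C)(C)C)=C\[C@H]1O[Al-](OCCOC)(OCCOC)C(CO[Si](C)(C)C(C)(C)C)=C1 | intermediate (not isolated)
12 | (2Z,4R,5E)-1-[(tert-butyldimethylsilyl)oxy]-6-{[(tert-butyldiphenylsilyl)oxy]methyl}-2-iodo-8-(trimethylsilyl)octa-2,5-dien-7-yn-4-ol | C[Si](C)(C)C#C/C(CO[Si](c1ccccc1)(c1ccccc1)C(C)(C)C)=C\[C@H](/C=C(\I)CO[Si](C)(C)C(C)(C)C)O | intermediate
13 | (5R)-3-{[(tert-butyldimethylsilyl)oxy]methyl}-5-[(E)-2-{[(tert-butyldiphenylsilyl)oxy]methyl}-4-(trimethylsilyl)but-1-en-3-yn-1-yl]furan-2(5H)-one | C[Si](C)(C)C#C/C(CO[Si](c1ccccc1)(c1ccccc1)C(C)(C)C)=C\[C@H]1OC(=O)C(CO[Si](C)(C)C(C)(C)C)=C1 | intermediate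
14 | (5R)-3-(bromomethyl)-5-[(E)-2-{[(tert-butyldiphenylsilyl)oxy]methyl}-4-(trimethylsilyl)but-1-en-3-yn-1-yl]furan-2(5H)-one | C[Si](C)(C)C#C/C(CO[Si](c1ccccc1)(c1ccccc1)C(C)(C)C)=C\[C@H]1OC(=O)C(CBr)=C1 | intermediate
15 | (R)-citramalic acid [(R)-2-hydroxy-2-methylbutanedioic acid] | OC(=O)C[C@@](C(=O)O)(C)O | starting material
16 | (R)-2-methylbutane-1,2,4-triol | OCC[C@@](CO)(C)O | intermediate
17 | (R)-2-(2,2,4-trimethyl-1,3-dioxolan-4-yl)ethan-1-ol | OCC[C@@]1(C)OC(C)(C)OC1 | intermediate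
18 | (R)-2-(2,2,4-trimethyl-1,3-dioxolan-4-yl)acetaldehyde | O=CC[C@@]1(C)OC(C)(C)OC1 | intermediate
19 | allylchromium dichloride from 14 (trivalent chromium on C13) | C[Si](C)(C)C#C/C(CO[Si](c1ccccc1)(c1ccccc1)C(C)(C)C)=C\[C@H]1OC(=O)C(C[Cr](Cl)Cl)=C1 | intermediate (not isolated)
20 | trans α-methylene lactone with free 8-hydroxyl, (6R,7R,8S,10R): (4R,5R)-4-{(1S)-1-hydroxy-2-[(4R)-2,2,4-trimethyl-1,3-dioxolan-4-yl]ethyl}-3-methylidene-5-[(E)-2-{[(tert-butyldiphenylsilyl)oxy]methyl}-4-(trimethylsilyl)but-1-en-3-yn-1-yl]oxolan-2-one | C[Si](C)(C)C#C/C(CO[Si](c1ccccc1)(c1ccccc1)C(C)(C)C)=C\[C@H]1OC(=O)C(=C)[C@@H]1[C@@H](O)C[C@@]1(C)OC(C)(C)OC1 | intermediate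
21 | methacrylic acid | C=C(C)C(=O)O | starting material
22 | 8-methacrylate with inverted C8, (6R,7R,8R,10R), alkyne still C-silylated, C1/C10 diol as acetonide | C[Si](C)(C)C#C/C(CO[Si](c1ccccc1)(c1ccccc1)C(C)(C)C)=C\[C@H]1OC(=O)C(=C)[C@@H]1[C@H](OC(=O)C(C)=C)C[C@@]1(C)OC(C)(C)OC1 | intermediate
23 | 1-iodoalkyne acetonide (6R,7R,8R,10R) | IC#C/C(CO[Si](c1ccccc1)(c1ccccc1)C(C)(C)C)=C\[C@H]1OC(=O)C(=C)[C@@H]1[C@H](OC(=O)C(C)=C)C[C@@]1(C)OC(C)(C)OC1 | intermediate
24 | 1-iodoalkyne 1,10-diol (6R,7R,8R,10R) | IC#C/C(CO[Si](c1ccccc1)(c1ccccc1)C(C)(C)C)=C\[C@H]1OC(=O)C(=C)[C@@H]1[C@H](OC(=O)C(C)=C)C[C@@](CO)(C)O | intermediate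
25 | 1-iodoalkyne α-hydroxy aldehyde (6R,7R,8R,10R) | IC#C/C(CO[Si](c1ccccc1)(c1ccccc1)C(C)(C)C)=C\[C@H]1OC(=O)C(=C)[C@@H]1[C@H](OC(=O)C(C)=C)C[C@@](C=O)(C)O | intermediate
26 | alkynylchromium dichloride from 25 (trivalent chromium on C2) | Cl[Cr](Cl)C#C/C(CO[Si](c1ccccc1)(c1ccccc1)C(C)(C)C)=C\[C@H]1OC(=O)C(=C)[C@@H]1[C@H](OC(=O)C(C)=C)C[C@@](C=O)(C)O | intermediate (not isolated)
27 | ten-membered cyclic ynediol: C1 carbinol (epimers), C2≡C3, C4=C5 (C3 cis to C6), 6,12-trans α-methylene lactone, 8-methacrylate, C10 tertiary OH, 15-O-TBDPS; 6R,7R,8R,10R | C=C(C)C(=O)O[C@@H]1C[C@@](C)(O)C(O)C#C/C(CO[Si](c2ccccc2)(c2ccccc2)C(C)(C)C)=C\[C@H]2OC(=O)C(=C)[C@@H]21 | intermediate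
28 | ten-membered cyclic 10-hydroxy-2-yn-1-one (C1 ketone), otherwise as 27 | C=C(C)C(=O)O[C@@H]1C[C@@](C)(O)C(=O)C#C/C(CO[Si](c2ccccc2)(c2ccccc2)C(C)(C)C)=C\[C@H]2OC(=O)C(=C)[C@@H]21 | intermediate (not isolated)
29 | 15-O-TBDPS ether of the target (furan-3(2H)-one bridging C3 and C10; 4Z; 6R,7R,8R,10R) | C=C(C)C(=O)O[C@@H]1C[C@@]2(C)OC(=CC2=O)/C(CO[Si](c3ccccc3)(c3ccccc3)C(C)(C)C)=C\[C@H]2OC(=O)C(=C)[C@@H]21 | intermediate
30 | target CNP0180483.5 (4Z; 6R,7R,8R,10R) | C=C(C)C(=O)O[C@@H]1C[C@@]2(C)OC(=CC2=O)/C(CO)=C\[C@H]2OC(=O)C(=C)[C@@H]21 | target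

**Step count.** Total: 19 steps. Longest linear sequence: 16 steps (steps 1–8, then 12–19); steps 9–11 form the three-step side branch.

**Steps most likely to fail**

1. Step 17 (macrocyclisation). The ring must hold a nearly linear C1–C2≡C3–C4 unit, so oligomerisation or protonation of the alkynylchromium by the free tertiary hydroxyl may outrun ring closure. Fallback, setting out from iodoalkyne 23 and coming back at 29: syn-hydroboration of the iodoalkyne with dicyclohexylborane and protonolysis with acetic acid would give the (Z)-iodoalkene acetonide F4, which removes the alkyne strain. Acetonide hydrolysis (aqueous AcOH) gives the (Z)-iodoalkene diol F5 and IBX the (Z)-iodoalkene hydroxy aldehyde F6. CrCl2/NiCl2 closes the ten-membered cis,cis-dienediol F7 with retention of the alkenyl geometry, and IBX gives the cross-conjugated hydroxy dienone F8. A Wacker-type oxidative 5-endo cyclisation of the C10 hydroxyl onto C3 (Pd(OCOCF3)2 10 mol %, O2, DMSO; oxypalladation, then β-hydride elimination) then closes the furanone as the last ring and gives 29.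

2. Step 13 (Mitsunobu inversion). At the hindered C8 carbinol, elimination toward C7 or participation of the lactone carbonyl may compete with SN2 displacement. Fallback, setting out from bromide 14 (with aldehyde 18) and coming back at 22: hexabutylditin with Pd(PPh3)4 converts 14 into the allylstannane F2. BF3·OEt2-promoted addition of F2 to 18 at −78 °C goes through an open transition state, which should favour the syn (8R) carbinol F3 directly, again on the lactone face anti to the C6 substituent. Acylation of F3 with methacrylic anhydride/DMAP proceeds with retention and gives 22.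

3. Step 6 (directed hydroalumination). Hydride delivery to the conjugated, cis-disposed enyne or alkoxide cyclisation onto that alkyne may compete with the propargylic reduction. Fallback, setting out from 10 and coming back at 12: trans-hydrosilylation with Et3SiH and [Cp*Ru(MeCN)3]PF6 (2 mol %, CH2Cl2, 0 °C) places silicon on C11, distal to the free hydroxyl and cis to C6, giving the (Z)-vinylsilane F1. Iododesilylation of F1 with NIS in hexafluoroisopropanol proceeds with retention and gives 12.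

**Further compounds**

F1 | step 6 | (2Z,4R,5E)-1-[(tert-butyldimethylsilyl)oxy]-6-{[(tert-butyldiphenylsilyl)oxy]methyl}-2-(triethylsilyl)-8-(trimethylsilyl)octa-2,5-dien-7-yn-4-ol | C[Si](C)(C)C#C/C(CO[Si](c1ccccc1)(c1ccccc1)C(C)(C)C)=C\[C@H](/C=C(\[Si](CC)(CC)CC)CO[Si](C)(C)C(C)(C)C)O
F2 | step 13 | (5R)-3-[(tributylstannyl)methyl]-5-[(E)-2-{[(tert-butyldiphenylsilyl)oxy]methyl}-4-(trimethylsilyl)but-1-en-3-yn-1-yl]furan-2(5H)-one | C[Si](C)(C)C#C/C(CO[Si](c1ccccc1)(c1ccccc1)C(C)(C)C)=C\[C@H]1OC(=O)C(C[Sn](CCCC)(CCCC)CCCC)=C1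
F3 | step 13 | C8 epimer of 20 with free 8-hydroxyl (6R,7R,8R,10R) | C[Si](C)(C)C#C/C(CO[Si](c1ccccc1)(c1ccccc1)C(C)(C)C)=C\[C@H]1OC(=O)C(=C)[C@@H]1[C@H](O)C[C@@]1(C)OC(C)(C)OC1
F4 | step 17 | (Z)-iodoalkene acetonide (C2=C3 cis, C2–I; otherwise as 23) | I/C=C\C(CO[Si](c1ccccc1)(c1ccccc1)C(C)(C)C)=C/[C@H]1OC(=O)C(=C)[C@@H]1[C@H](OC(=O)C(C)=C)C[C@@]1(C)OC(C)(C)OC1
F5 | step 17 | (Z)-iodoalkene 1,10-diol | I/C=C\C(CO[Si](c1ccccc1)(c1ccccc1)C(C)(C)C)=C/[C@H]1OC(=O)C(=C)[C@@H]1[C@H](OC(=O)C(C)=C)C[C@@](CO)(C)O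
F6 | step 17 | (Z)-iodoalkene α-hydroxy aldehyde | I/C=C\C(CO[Si](c1ccccc1)(c1ccccc1)C(C)(C)C)=C/[C@H]1OC(=O)C(=C)[C@@H]1[C@H](OC(=O)C(C)=C)C[C@@](C=O)(C)O
F7 | step 17 | ten-membered cyclic cis,cis-2,4-diene-1,10-diol (C1 carbinol epimers) | C=C(C)C(=O)O[C@@H]1C[C@@](C)(O)C(O)/C=C\C(CO[Si](c2ccccc2)(c2ccccc2)C(C)(C)C)=C/[C@H]2OC(=O)C(=C)[C@@H]21
F8 | step 17 | ten-membered cyclic 10-hydroxy-cis,cis-2,4-dien-1-one | C=C(C)C(=O)O[C@@H]1C[C@@](C)(O)C(=O)/C=C\C(CO[Si](c2ccccc2)(c2ccccc2)C(C)(C)C)=C/[C@H]2OC(=O)C(=C)[C@@H]21
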